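Late in Thursday's run the target is still sinking, from 21.2% to 18.7%, while the isomer of the product A ends at 1.7%, each reading with a scatter of 0.5 percentage points. We reckon the late ratio from the isomer's slow climb.

| setting | Saturday's | Thursday's | flask |
|---|---|---|---|
| starting material | 2 M | 2 M | 2.0 M |
| protic impurity | 0.40 M | 0.80 M | 0.400 M |
| catalyst | 2 mM | 2 mM | 2.0 mM |
| remark | the very flask that is asked about, followed so far | run made earlier |  |
| time |  |  | 3.0 d |

- Saturday's (time / h: isomer of the product A / %, target / %): 5.00: 0, 15.8; 10.0: 1.1, 20.1; 15.0: 1.0, 22.2; 20.0: 0.7, 23.7
- Thursday's (time / d: isomer of the product A / %, target / %): 0.833: 1.4, 21.2; 1.67: 0.4, 20.4; 2.50: 1.4, 19.5; 3.00: 1.7, 18.7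

(readings scatter by 0.5 percentage points)

- what was read earlier has a scatter of 0.5 percentage points, one standard deviation

* ratio of isomer of the product A to target at 20 min
* ratio of isomer of the product A to target at 5.0 h
* ratio of isomer of the product A to target at 3.0 d
* which of isomer of the product A and target there is more of at 3.0 d

Thursday's readings, fitted to a straight line through zero, give 0.00557 d⁻¹. This slope, the fraction of the charge that appears as the isomer per day, we call the creep. Multiplied by the time and divided by the target, it gives the ratio.

Saturday's run offers a second way, and its line gives 0.0128 d⁻¹, steeper than Thursday's. The two part, but not firmly. Saturday's slope has a standard error of 0.00438 d⁻¹, wider than the 0.00116 d⁻¹ of Thursday's, so the gap is 1.60 combined errors. Saturday's line is the one that cheats: it stretches small readings from 20.0 h out to 3.0 d, whereas Thursday's last reading stands at 3.00 d. Thursday's flask did carry twice the protic impurity, and these runs cannot show what that does to the slope.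

So we commit to 1.67% of the isomer at 3.0 d. Over Saturday's last target, 23.7%, that makes a ratio of 0.0705, and the steeper line would give 0.162; the target leads on both. Early ratios we cannot resolve: one scatter over the target at 5.00 h is already 0.0316.

The forecast gave 0.025, 0.03 and 0.055, with the lead to the target, and said “target clearly leads”.

The simulation gives 0.0174 at 20 min, 0.0208 at 5.0 h and 0.0896 at 3.0 d, with the target ahead, 23.5% against 2.11%.

    starting material + catalyst ⇌ target + catalyst, rate k1*[starting material]*[catalyst] forward; the back reaction follows from the equilibrium constant (K = 0.920, k = 32.0 L mol⁻¹ h⁻¹)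
    starting material ⇌ isomer of the product A (K = 0.440, k = 0.00110 h⁻¹)
    starting material + catalyst ⇌ isomer of the product B + catalyst, rate k3*[starting material]*[catalyst] forward; the back reaction follows from the equilibrium constant (K = 1.20, k = 110 L mol⁻¹ h⁻¹)
    starting material + protic impurity → quenched substrate (k = 0.0640 L mol⁻¹ h⁻¹)

At 3.0 d this flask holds 25% of its starting material and 2.11% of the isomer, above the 1.67% from the creep. In the neighbour flask, with the catalyst cut to 8.0 × 10⁻⁴ M, the target stands at 22.5% at 3.0 d, so the creep gives a ratio of 0.0743. That flask reaches 0.102, with 2.30% of the isomer.

The numbers in the tables were computed with constants of no real substance; the scatter is artificial.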